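## Retrosynthetic overview
1. The hydroxyquinone comes from a 2-alkylresorcinol by a late Teuber oxidation. The resorcinol is symmetric, so both free ring positions give the same product.
2. The exocyclic C8=C12 alkene comes from an equatorial 8α tertiary alcohol, and that alcohol from the drim-7-ene. Hydration followed by anti elimination moves the site of proton loss.
3. Ring A, then ring B, and C5, C9 and C10 are all set in one reagent-controlled, proton-initiated chair–chair bicyclisation of the acetylated farnesylresorcinol.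
4. The farnesylresorcinol comes from 3,5-dihydroxybenzyl alcohol and (E,E)-farnesol by direct C-farnesylation between the two OH groups.

Assumption: the (R)-binaphthol reagent is taken to give the (5S,10S) series, the sense it shows with homofarnesyl ethers. If the sense is opposite here, the (S)-reagent is used.

Numbering note: decalin carbons carry drimane numbers. C4 bears the gem-dimethyl group, C5 and C10 are the ring fusion, C9 bears C11H2-aryl, and C12 sits on C8.

## Route

Step 1
Reactants: 1 3,5-dihydroxybenzyl alcohol; 2 (2E,6E)-farnesol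
Product: 3 2-[(2E,6E)-farnesyl]-5-(hydroxymethyl)benzene-1,3-diol
Conditions: acidic Al2O3, ClCH2CH2Cl, 83 °C, 8 h (1 in twofold excess)
Reagents that add atoms: none
Why: Alumina-templated Friedel–Crafts allylation, in which both surface-bound phenol groups steer the farnesyl cation equivalent to the carbon between them (as in the one-step preparations of cannabigerol and grifolin), the E geometry is kept and no stereocentre is formed.

Step 2
Reactants: 3 2-[(2E,6E)-farnesyl]-5-(hydroxymethyl)benzene-1,3-diol
Product: 4 2-[(2E,6E)-farnesyl]-5-(acetoxymethyl)-1,3-phenylene diacetate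
Conditions: Ac2O, pyridine, DMAP (5 mol %), CH2Cl2, 0 to 23 °C
Reagents that add atoms: acetic anhydride CC(=O)OC(C)=O
Why: Exhaustive O-acetylation makes both phenol oxygens non-nucleophilic, which prevents chroman formation in step 3, and removes every protic group that could act as an achiral proton source.

Step 3
Reactants: 4 2-[(2E,6E)-farnesyl]-5-(acetoxymethyl)-1,3-phenylene diacetate
Product: 6 2-{[(1S,4aS,8aS)-2,5,5,8a-tetramethyl-1,4,4a,5,6,7,8,8a-octahydronaphthalen-1-yl]methyl}-5-(acetoxymethyl)-1,3-phenylene diacetate (drim-7-ene), via monocyclic cyclofarnesyl triacetate 5 (not isolated)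
Conditions: (R)-2-(2-fluorobenzyloxy)-2'-hydroxy-1,1'-binaphthyl (4.4 equiv), SnCl4 (4.0 equiv), toluene, −78 °C, 72 h; then CF3CO2H (4 equiv), SnCl4 (2 equiv), CH2Cl2, −78 °C, 24 h
Reagents that add atoms: none
Why: Lewis-acid-assisted chiral Brønsted acid polyene cyclisation (a reagent class proven on O-acylated 2-farnesylphenols), in which the SnCl4-activated binaphthol proton adds to one face of the terminal alkene, the E,E-triene folds chair–chair so that anti additions set 5S, 10S and 9S (trans fusion, equatorial CH2Ar), the achiral acid stage re-protonates 5 and closes ring B under control of C5, and the C8 cation, with no nucleophile in reach, loses the axial C7 proton.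

Step 4
Reactants: 6 drim-7-ene triacetate
Product: 8 2-{[(1R,2R,4aS,8aS)-2-hydroxy-2,5,5,8a-tetramethyldecahydronaphthalen-1-yl]methyl}-5-(acetoxymethyl)-1,3-phenylene diacetate (8α-alcohol), via 8α-hydroperoxide 7 (not isolated)
Conditions: Mn(dpm)3 (10 mol %), PhSiH3 (2.5 equiv), O2 (1 atm), i-PrOH/CH2Cl2, 0 °C; then PPh3; recrystallise to raise ee
Reagents that add atoms: dioxygen O=O
Why: Mukaiyama hydration by metal-hydride hydrogen-atom transfer, in which H· adds to C7 (or to C12 of the minor exocyclic isomer, which converges on the same radical) and the tertiary C8 radical takes up O2 from the α face, away from the axial C10 methyl, setting the equatorial 8α (8R) C–O bond.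

Step 5
Reactants: 8 8α-alcohol triacetate
Product: 10 2-{[(1S,4aS,8aS)-5,5,8a-trimethyl-2-methylidenedecahydronaphthalen-1-yl]methyl}-5-(acetoxymethyl)-1,3-phenylene diacetate, via 8α-chlorosulfite 9 (not isolated)
Conditions: SOCl2 (3 equiv), pyridine (10 equiv), CH2Cl2, −78 to −30 °C
Reagents that add atoms: none
Why: Anti E2 elimination of an equatorial chlorosulfite in a rigid trans-decalin (Barton's rule for tertiary methyl carbinols, known for 8α-hydroxy drimanes and labdanes), where no ring C–H can be antiperiplanar to the equatorial C8–O bond but a C12–H can, so the exocyclic alkene forms and C9 is untouched.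

Step 6
Reactants: 10 exocyclic alkene triacetate
Product: 12 tauranin, via free triol 11 (not isolated)
Conditions: K2CO3 (0.3 equiv), MeOH, Ar, 0 to 23 °C; then KH2PO4 buffer (pH 6.5), (KSO3)2NO (2.5 equiv), acetone/H2O, 0 to 23 °C; then citric acid to pH 4, 0 °C
Reagents that add atoms: potassium nitrosodisulfonate (KSO3)2NO [K+].[K+].[O]N(S(=O)(=O)[O-])S(=O)(=O)[O-]
Why: Base-catalysed transesterification frees the resorcinol, and the Teuber oxidation then oxygenates the C–H para to one phenol (both such positions are equivalent) to give the 2-hydroxy-1,4-quinone under near-neutral conditions, which leave the alkene, the CH2OH group and all three stereocentres alone.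

## Compound list
1 | 3,5-dihydroxybenzyl alcohol | OCc1cc(O)cc(O)c1 | starting material
2 | (2E,6E)-farnesol | CC(C)=CCC/C(C)=C/CC/C(C)=C/CO | starting material
3 | 2-[(2E,6E)-farnesyl]-5-(hydroxymethyl)benzene-1,3-diol | CC(C)=CCC/C(C)=C/CC/C(C)=C/Cc1c(O)cc(CO)cc1O | intermediate
4 | 2-[(2E,6E)-farnesyl]-5-(acetoxymethyl)-1,3-phenylene diacetate | CC(C)=CCC/C(C)=C/CC/C(C)=C/Cc1c(OC(C)=O)cc(COC(C)=O)cc1OC(C)=O | intermediate
5 | 2-{(2E)-3-methyl-5-[(1S)-2,6,6-trimethylcyclohex-2-en-1-yl]pent-2-en-1-yl}-5-(acetoxymethyl)-1,3-phenylene diacetate (not isolated) | CC1=CCCC(C)(C)[C@@H]1CC/C(C)=C/Cc1c(OC(C)=O)cc(COC(C)=O)cc1OC(C)=O | intermediate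
6 | (5S,9S,10S)-drim-7-en-11-yl resorcinol triacetate | CC1=CC[C@H]2C(C)(C)CCC[C@]2(C)[C@H]1Cc1c(OC(C)=O)cc(COC(C)=O)cc1OC(C)=O | intermediate
7 | 8α-hydroperoxydriman-11-yl resorcinol triacetate (not isolated) | C[C@@]1(OO)CC[C@H]2C(C)(C)CCC[C@]2(C)[C@H]1Cc1c(OC(C)=O)cc(COC(C)=O)cc1OC(C)=O | intermediate
8 | 8α-hydroxydriman-11-yl resorcinol triacetate (OH equatorial, 8β-methyl axial) | C[C@@]1(O)CC[C@H]2C(C)(C)CCC[C@]2(C)[C@H]1Cc1c(OC(C)=O)cc(COC(C)=O)cc1OC(C)=O | intermediate
9 | 8α-chlorosulfite of 8 (not isolated) | C[C@@]1(OS(=O)Cl)CC[C@H]2C(C)(C)CCC[C@]2(C)[C@H]1Cc1c(OC(C)=O)cc(COC(C)=O)cc1OC(C)=O | intermediate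
10 | (5S,9S,10S)-drim-8(12)-en-11-yl resorcinol triacetate | C=C1CC[C@H]2C(C)(C)CCC[C@]2(C)[C@H]1Cc1c(OC(C)=O)cc(COC(C)=O)cc1OC(C)=O | intermediate
11 | 2-{[(1S,4aS,8aS)-5,5,8a-trimethyl-2-methylidenedecahydronaphthalen-1-yl]methyl}-5-(hydroxymethyl)benzene-1,3-diol (not isolated) | C=C1CC[C@H]2C(C)(C)CCC[C@]2(C)[C@H]1Cc1c(O)cc(CO)cc1O | intermediate
12 | tauranin, 2-hydroxy-6-(hydroxymethyl)-3-{[(1S,4aS,8aS)-5,5,8a-trimethyl-2-methylidenedecahydronaphthalen-1-yl]methyl}cyclohexa-2,5-diene-1,4-dione | C=C1CC[C@H]2C(C)(C)CCC[C@]2(C)[C@H]1CC1=C(O)C(=O)C(CO)=CC1=O | target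

## Step count and risks
Total step count: 6. Longest linear sequence: 6.

**The cyclisation (step 3) carries the most risk.**
- Three ester groups bind SnCl4, the ee may fall short, ring B may close incompletely, and the alkene isomer ratio is not controlled.
- The fallback changes from reagent control to substrate control and from a cationic to a radical cascade, and it sets out from 4.
- The terminal alkene is epoxidised with the enantiomer of the fructose-derived Shi ketone and KHSO5 at pH 8, run to partial conversion. This gives 2-[(2E,6E,10S)-10,11-epoxyfarnesyl]-5-(acetoxymethyl)-1,3-phenylene diacetate F1.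
- Cp2TiCl (from Cp2TiCl2 and Mn dust in THF, trivalent titanium) opens the epoxide homolytically. Two 6-endo radical closures follow, and β-hydrogen loss ends the cascade at the exocyclic alkene. The product is 3β-hydroxydrim-8(12)-en-11-yl resorcinol triacetate F2.
- 1,1'-Thiocarbonyldiimidazole then gives the 3β-(imidazol-1-ylthiocarbonyloxy) derivative F3, and Bu3SnH/AIBN removes the oxygen.
- This comes back to the route at 10, so steps 4 and 5 are no longer needed.

**The hydration (step 4) is second.**
- The C7=C8 alkene is hindered, any tetrasubstituted C8=C9 isomer is inert to hydrogen-atom transfer, and the α/β ratio at C8 is uncertain.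
- The fallback replaces radical hydration and polar elimination by polar addition and radical desaturation, and it sets out from 6.
- Dry HBr in CH2Cl2 at −78 °C converts every alkene isomer into the 8-bromodriman-11-yl resorcinol triacetate F4.
- Halogen-atom transfer with 4CzIPN and Et3N under blue light gives the C8 radical.
- The divalent cobalt formed from Co(dmgH)2(py)Cl then takes the most accessible β-hydrogen, which is on C12.
- This comes back at 10 and skips step 5.

**The farnesylation (step 1) is third.**
- The polar triol may stick to the alumina, and attack at the other ring positions or on oxygen may compete.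
- The fallback uses an aryl anion in place of the Friedel–Crafts reaction, and it sets out from 2.
- PBr3 gives (2E,6E)-farnesyl bromide F5.
- Purchased 4-bromo-3,5-dimethoxybenzyl alcohol is treated with n-BuLi (2.1 equiv, THF, −78 °C) and alkylated with F5. This gives {4-[(2E,6E)-farnesyl]-3,5-dimethoxyphenyl}methanol F6.
- Neat MeMgI at 160 °C cleaves both methyl ethers without acid.
- This comes back at 3.

## Further compounds
F1 | step 3 | 2-[(2E,6E,10S)-10,11-epoxyfarnesyl]-5-(acetoxymethyl)-1,3-phenylene diacetate | CC1(C)O[C@H]1CC/C(C)=C/CC/C(C)=C/Cc1c(OC(C)=O)cc(COC(C)=O)cc1OC(C)=O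
F2 | step 3 | 3β-hydroxydrim-8(12)-en-11-yl resorcinol triacetate | C=C1CC[C@H]2C(C)(C)[C@@H](O)CC[C@]2(C)[C@H]1Cc1c(OC(C)=O)cc(COC(C)=O)cc1OC(C)=O
F3 | step 3 | 3β-(imidazol-1-ylthiocarbonyloxy)drim-8(12)-en-11-yl resorcinol triacetate | C=C1CC[C@H]2C(C)(C)[C@@H](OC(=S)n3ccnc3)CC[C@]2(C)[C@H]1Cc1c(OC(C)=O)cc(COC(C)=O)cc1OC(C)=O
F4 | step 4 | 8-bromodriman-11-yl resorcinol triacetate (C8 epimers) | CC1(Br)CC[C@H]2C(C)(C)CCC[C@]2(C)[C@H]1Cc1c(OC(C)=O)cc(COC(C)=O)cc1OC(C)=O
F5 | step 1 | (2E,6E)-farnesyl bromide | CC(C)=CCC/C(C)=C/CC/C(C)=C/CBr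
F6 | step 1 | {4-[(2E,6E)-farnesyl]-3,5-dimethoxyphenyl}methanol | CC(C)=CCC/C(C)=C/CC/C(C)=C/Cc1c(OC)cc(CO)cc1OC
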